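**Assumption:** Kanzonol C is 2',4,4'-trihydroxy-3,3'-diprenylchalcone. It has no stereocenters, so the only stereochemical element is the (E)-enone, which the route sets thermodynamically.

## Retrosynthetic overview
- The target's enone C=C is disconnected by Claisen–Schmidt condensation into 3'-prenylresacetophenone (3) and 3-prenyl-4-hydroxybenzaldehyde (5).
- Each prenylated aryl carbonyl comes from ortho-C-prenylation of a commercial hydroxyaryl carbonyl (1 and 4) with prenyl bromide in aqueous base.
- No rings are formed. Both aromatic rings are commercial, and the prenyl groups are installed before the final condensation.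

## Route

**Step 1**
Reactants: 1 (2',4'-dihydroxyacetophenone, resacetophenone); 2 (prenyl bromide, 1-bromo-3-methylbut-2-ene)
Product: 3 (1-(2,4-dihydroxy-3-(3-methylbut-2-enyl)phenyl)ethan-1-one)
Conditions: KOH (2.2 equiv), H2O/MeOH, 0 °C to rt, 12 h; then 1 M HCl to pH 4
Reagents that add atoms: prenyl bromide, CC(C)=CCBr
Why: The resorcinol-type phenoxide is C-nucleophilic at C3 (between the two O atoms) in protic aqueous base, where hydrogen bonding suppresses O-alkylation, so this is a C-alkylation (SN2 at the primary allylic bromide, retaining the linear prenyl group). The 2'-OH is chelated to the C=O and the C5 position is less activated, so C3 is the major site; the O-prenyl and 3,5-diprenyl by-products are removed by chromatography.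

**Step 2**
Reactants: 4 (4-hydroxybenzaldehyde); 2 (prenyl bromide)
Product: 5 (4-hydroxy-3-(3-methylbut-2-enyl)benzaldehyde)
Conditions: NaOH (2.0 equiv), H2O, rt, 16 h; then 1 M HCl to pH 4
Reagents that add atoms: prenyl bromide, CC(C)=CCBr
Why: Phenoxide C-alkylation in water, with hydrogen-bonded oxygen, occurs ortho to the O⁻ (both ortho positions are equivalent, so one product). Using about 1 equiv of prenyl bromide limits dialkylation. The aldehyde is untouched because it is dilute and cold enough to avoid Cannizzaro reaction.

**Step 3**
Reactants: 3 (3'-prenylresacetophenone); 5 (4-hydroxy-3-prenylbenzaldehyde)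
Product: 6 (kanzonol C, (E)-1-(2,4-dihydroxy-3-prenylphenyl)-3-(4-hydroxy-3-prenylphenyl)prop-2-en-1-one)
Conditions: 50% aq KOH (about 6 equiv), EtOH, rt, 48–72 h, N2, dark; then 1 M HCl to pH 3–4
Reagents that add atoms: none
Why: Claisen–Schmidt (aldol condensation followed by E1cB dehydration) of the acetophenone enolate with the non-enolisable aldehyde gives the conjugated enone. The (E)-geometry is set by thermodynamic control in the dehydration, so there is no stereocenter to scramble. The phenols stay as phenoxides, which protects them and the prenyl alkenes under the basic conditions.

## Final check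
- **Structure match:** Ring A has C1'-C(=O), 2'-OH, 3'-prenyl, 4'-OH and H at 5' and 6'. Ring B has 3-prenyl and 4-OH. The enone is E. This matches the target SMILES.
- **Atom accounting:** 3 (C13H16O3) + 5 (C12H14O2) − H2O = C25H28O4, which is kanzonol C.
- **Functional-group survival:** Prenyl alkenes are never exposed to strong acid (work-up only to pH 3–4). No protecting groups are used.
- **Stereochemistry:** There are no stereocenters. E-alkene geometry is set in step 3 and is not altered afterwards.

## Compound list
1 | 2',4'-dihydroxyacetophenone (resacetophenone) | CC(=O)c1ccc(O)cc1O | starting material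
2 | prenyl bromide (1-bromo-3-methylbut-2-ene) | CC(C)=CCBr | starting material
3 | 1-(2,4-dihydroxy-3-prenylphenyl)ethan-1-one | CC(=O)c1ccc(O)c(CC=C(C)C)c1O | intermediate
4 | 4-hydroxybenzaldehyde | O=Cc1ccc(O)cc1 | starting material
5 | 4-hydroxy-3-prenylbenzaldehyde | O=Cc1ccc(O)c(CC=C(C)C)c1 | intermediate
6 | kanzonol C | CC(C)=CCc1cc(/C=C/C(=O)c2ccc(O)c(CC=C(C)C)c2O)ccc1O | target

**Total steps:** 3. **Longest linear sequence:** 2 steps (1 → 3 → 6), with the other branch 4 → 5 converging in step 3.

## Three steps most likely to fail
1. **Step 2 (C-prenylation of 4-hydroxybenzaldehyde).** The phenoxide is deactivated, so O-alkylation, dialkylation and low conversion are likely.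
   - Fallback: start from 3-bromo-4-hydroxybenzaldehyde. Protect the phenol as its MOM ether and the aldehyde as the dimethyl acetal, then form the aryl Grignard and couple it with prenyl bromide under CuI catalysis, which keeps the linear SN2 product. Remove the acetal and MOM groups with mild acid (PPTS, MeOH/H2O) to give 5.
2. **Step 1 (regioselective C3-prenylation of resacetophenone).** Mixtures of O-prenyl, 3,5-diprenyl and 5-prenyl products would lower the yield.
   - Fallback: brominate resacetophenone at C3 with NBS, protect both phenols as MOM ethers, and install the prenyl group by Pd-catalysed cross-coupling with a prenylboron or prenylzinc reagent, checking that the linear isomer is obtained. Then remove the MOM groups to give 3.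
3. **Step 3 (Claisen–Schmidt with three free phenols).** The polyphenoxide is poorly electrophilic and nucleophilic, so conversion may stall and the prenyl groups may suffer oxidative side reactions.
   - Fallback: protect the phenols of 3 and 5 as MOM ethers, condense with NaOH/EtOH, then remove the MOM groups under mild acid (PPTS, t-BuOH, 60 °C) to give 6.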